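Late in a run X and Z fall together, and that common fall is what I watched, reckoning with the fraction left and not the fraction made.

    E ⇌ X (K1 = 12, k1 = 0.012 /s)
    Z → D (k2 = 0.0012 /s)
    X ⇌ Z (K3 = 0.36, k3 = 0.0039 /s)
    X + G → X.G (k4 = 0.026 /M/s)
    X → Q (k5 = 0.0076 /s)

common to all: G 2.00 mM

| flask | E | time | remark |
|---|---|---|---|
| delta | 0.10 M | 4.0 min | a closed flask charged with all of it at once and left for 4.0 min |
| beta | 0.10 M (fed, over 3.20 min) | 4.0 min | all but E at the start; E goes in evenly over 3.20 min, the run ends at 4.0 min |
| theta | 0.10 M |  | one stirred flow tank at steady state, fed with the mixture as stated, mean residence time 20.0 min |
| epsilon | 0.10 M |  | one stirred flow tank at steady state, fed with the mixture as stated, mean residence time 4.0 min |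

* the set-up with the highest amount of X at the outlet or at the end, in percent of the E put in ("none" if the first two lie within 2 percentage points) (delta / beta / theta / epsilon / none)
* amount of X at the outlet or at the end, in percent of the E put in, delta
* amount of X at the outlet or at the end, in percent of the E put in, beta
* amount of X at the outlet or at the end, in percent of the E put in, theta
* amount of X at the outlet or at the end, in percent of the E put in, epsilon

I ranked the rates from the fastest down. X and Z trade at 0.0147 /s, forward and backward constants added, which is faster than the 0.012 /s at which E turns into X. So I let Z stand to X as 0.36, a loose step with two rates so near. The way back from X to E, at 0.00100 /s, is slower than the way there, and I dropped it. G, held at its starting concentration, takes X in pseudo-first-order fashion at 5.20 × 10⁻⁵ /s, less than the 0.0076 /s of the step to Q.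

Below these stands the rung I carried: X and Z as one pool, whose exits to Q, X.G and D are each weighted by the pool's share in X or Z. I called the leak the constant at which that pool shrinks, 0.00594 /s. E fills the pool about twice as fast as it leaks, and the pool's mean life of 2.80 min is shorter than the delta run.

In a closed flask, the pool holds the constant of E over the difference of the two constants, times the gap between the fraction of pool left and the fraction of E left. X is 73.5% of the pool, so delta gave me 26.8%. In beta the E has a mean age of 2.40 min, younger than in delta, and the same sum at that age gave 36.0%. In a stirred tank at steady state, a first-order loss leaves a fraction of one over one plus constant times residence time. For the pool in theta that is 12.3%, so theta gave 8.45% and epsilon 22.5%. Beta stood highest in my reckoning.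

The forecast also named beta, but lower than mine for delta and beta, at 24.4% and 33.5%, with 8.5% for theta and 23.1% for epsilon, holding that “the network behaves almost linearly”.

The flask gave beta as highest, with 33.5%, then delta 24.4%, epsilon 23.1% and theta 8.51%, so delta and beta lay 2.4 percentage points and 2.5 points under my figures. At the end of delta Z stood at 9.30%, a reading of 0.381 for Z over X. Now take the epsilon tank with its residence time raised to 40.0 min, ten times what it was. The leak leaves 6.55% of the pool, which makes 4.65% as X, and that tank read 4.68%.

The numbers of this flask stand for no real mixture; the rest is arithmetic.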